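**Plan**
- Cuts: in unit 1 (the 5-hydroxy-7-methoxy-6-methylflavone) O1–C2 and C2–C3. Between the halves, the biaryl bond C3'(unit 1)–C8(unit 2). In unit 2 (the apigenin half) C2–C3 and O1–C8a.
- Forward: a fluoro ketone (ring A of unit 2) and a ring B boronate are joined by Suzuki coupling. A Claisen condensation adds C2 and ring B of unit 2, and fluoride displacement closes the unit 2 pyranone. The unmasked ring B aldehyde is then condensed with the ring A acetophenone of unit 1, the second pyranone is closed oxidatively, and all protecting groups are removed in one operation.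
- Enabling feature: O1 of unit 2 has to bond to C8a, the ring A carbon between aryl-bearing C8 and C4a, and not to C5. With fluorine on C8a, ortho to the C4 ketone and meta to the C5 and C7 oxygens, only that carbon can be attacked, so the 8-aryl flavone and not the 6-aryl isomer must form.
- Stereochemistry: the target has no stereocentre. The only stereo element on the way, the E alkene of the chalcone, is erased in the oxidative closure.

Key step: step 9

Remark: the target SMILES defines no configuration for the biaryl axis, so no axial control is attempted and the material is taken as racemic or freely rotating about that bond.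

**Step 1**
Reactants: 1 5-fluororesorcinol
Product: 3 1-(2-fluoro-4,6-dihydroxyphenyl)ethanone, via ketiminium chloride 2 (not isolated)
Conditions: MeCN, ZnCl2, HCl (g), Et2O, 0 °C to rt; then H2O, reflux
Reagents that add atoms: acetonitrile CC#N; water O
Why: Houben–Hoesch acylation of a resorcinol goes para to one hydroxyl and ortho to the other (as in resacetophenone and orcacetophenone), here the carbon next to fluorine rather than the one between the two hydroxyls, and hydrolysis of the ketiminium salt should give the ketone.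

**Step 2**
Reactants: 3 1-(2-fluoro-4,6-dihydroxyphenyl)ethanone
Product: 4 1-[2,4-bis(benzyloxy)-6-fluorophenyl]ethanone
Conditions: BnBr, K2CO3, DMF, 60 °C
Reagents that add atoms: benzyl bromide BrCc1ccccc1
Why: Williamson ether synthesis in warm DMF should alkylate both phenols, including the hydrogen-bonded one ortho to the ketone, while the electron-rich phenoxide ring keeps the fluoride from being displaced.

**Step 3**
Reactants: 4 1-[2,4-bis(benzyloxy)-6-fluorophenyl]ethanone
Product: 5 1-[4,6-bis(benzyloxy)-3-bromo-2-fluorophenyl]ethanone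
Conditions: NBS, MeCN, 0 °C to rt
Reagents that add atoms: N-bromosuccinimide O=C1CCC(=O)N1Br
Why: electrophilic aromatic bromination should follow the pattern of 2,4-dialkoxyacetophenones, which react at C5, so attack is expected para to the 2-benzyloxy group at the fluorine-flanked carbon and not at the crowded carbon between the two benzyloxy groups.

**Step 4**
Reactants: 6 3-bromo-4-hydroxybenzaldehyde
Product: 7 4-(benzyloxy)-3-bromobenzaldehyde
Conditions: BnBr, K2CO3, DMF, rt
Reagents that add atoms: benzyl bromide BrCc1ccccc1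
Why: Williamson ether synthesis of an acidic para-formyl phenol is routine and leaves aldehyde and bromide untouched.

**Step 5**
Reactants: 7 4-(benzyloxy)-3-bromobenzaldehyde
Product: 8 2-[4-(benzyloxy)-3-bromophenyl]-1,3-dioxolane
Conditions: HOCH2CH2OH, TsOH·H2O (cat.), toluene, reflux, Dean–Stark
Reagents that add atoms: ethylene glycol OCCO
Why: acid-catalysed acetalisation driven by azeotropic removal of water masks the aldehyde against the enolate chemistry of steps 8 and 9.

**Step 6**
Reactants: 8 2-[4-(benzyloxy)-3-bromophenyl]-1,3-dioxolane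
Product: 9 2-[4-(benzyloxy)-3-(4,4,5,5-tetramethyl-1,3,2-dioxaborolan-2-yl)phenyl]-1,3-dioxolane
Conditions: B2pin2, PdCl2(dppf) (cat.), KOAc, 1,4-dioxane, 90 °C
Reagents that add atoms: bis(pinacolato)diboron CC1(C)OB(OC1(C)C)B1OC(C)(C)C(C)(C)O1
Why: Miyaura borylation of an aryl bromide with the weak base KOAc tolerates the acetal and the benzyl ether and gives a boronate stable enough to purify.

**Step 7**
Reactants: 5 1-[4,6-bis(benzyloxy)-3-bromo-2-fluorophenyl]ethanone; 9 2-[4-(benzyloxy)-3-(4,4,5,5-tetramethyl-1,3,2-dioxaborolan-2-yl)phenyl]-1,3-dioxolane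
Product: 10 1-{4,6-bis(benzyloxy)-3-[2-(benzyloxy)-5-(1,3-dioxolan-2-yl)phenyl]-2-fluorophenyl}ethanone
Conditions: Pd(OAc)2 (cat.), SPhos, K3PO4, toluene/H2O, 90 °C
Reagents that add atoms: none
Why: Suzuki–Miyaura coupling with a dialkylbiarylphosphine-ligated palladium catalyst is established for tri-ortho-substituted biaryls, and oxidative addition should take the C–Br bond and leave the C–F bond alone.

**Step 8**
Reactants: 10 1-{4,6-bis(benzyloxy)-3-[2-(benzyloxy)-5-(1,3-dioxolan-2-yl)phenyl]-2-fluorophenyl}ethanone; 11 methyl 4-(benzyloxy)benzoate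
Product: 12 1-{4,6-bis(benzyloxy)-3-[2-(benzyloxy)-5-(1,3-dioxolan-2-yl)phenyl]-2-fluorophenyl}-3-[4-(benzyloxy)phenyl]propane-1,3-dione
Conditions: LiN(SiMe3)2 (3 equiv), THF, −78 °C to rt; AcOH quench
Reagents that add atoms: none
Why: crossed Claisen condensation of the lithium enolate of the methyl ketone with a non-enolisable aryl ester is driven by deprotonation of the diketone, and the chelated lithium diketonate in THF at or below room temperature should not yet displace the fluoride.

**Step 9**
Reactants: 12 1-{4,6-bis(benzyloxy)-3-[2-(benzyloxy)-5-(1,3-dioxolan-2-yl)phenyl]-2-fluorophenyl}-3-[4-(benzyloxy)phenyl]propane-1,3-dione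
Product: 13 5,7-bis(benzyloxy)-2-[4-(benzyloxy)phenyl]-8-[2-(benzyloxy)-5-(1,3-dioxolan-2-yl)phenyl]-4H-chromen-4-one
Conditions: K2CO3, DMF, 80 °C
Reagents that add atoms: none
Why: K2CO3 converts the diketone into its enolate, whose oxygen at the 4-benzyloxybenzoyl end adds to the fluorine-bearing ring carbon (the future C8a) to give a Meisenheimer anion delocalised into the ortho ketone, and loss of fluoride completes an addition–elimination (SNAr). The closest known reaction is the base-mediated cyclisation of 1-(2-halophenyl)-1,3-diketones to flavones, applied here to a more hindered and more electron-rich ring. The pyranone closes as a six-membered ring by attack of oxygen on an sp2 carbon held in the plane of the enolate, 6-endo-trig with respect to the C8a=C4a bond that relays the charge to the C4 carbonyl, whereas closure through the other enolate oxygen would need a four-membered ring. No stereocentre is formed. The selectivity needed is between the two ring A carbons ortho to the acyl group, and it is secured because only one of them carries a leaving group, so the benzyloxy-bearing carbon (future C5) cannot be substituted and the 6-aryl isomer is excluded. Both benzyloxy groups are meta to the C–F carbon and so do not donate into the ring positions that take up the negative charge, and the reversibly formed enolate allows the slow, hindered attack to be driven by heating.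

**Step 10**
Reactants: 13 5,7-bis(benzyloxy)-2-[4-(benzyloxy)phenyl]-8-[2-(benzyloxy)-5-(1,3-dioxolan-2-yl)phenyl]-4H-chromen-4-one
Product: 14 4-(benzyloxy)-3-{5,7-bis(benzyloxy)-2-[4-(benzyloxy)phenyl]-4-oxo-4H-chromen-8-yl}benzaldehyde
Conditions: 1 M aq. HCl, THF, rt
Reagents that add atoms: water O
Why: acid-catalysed acetal hydrolysis should free the aldehyde under conditions to which the flavone and the benzyl ethers are inert.

**Step 11**
Reactants: 15 2,6-dimethoxytoluene
Product: 17 3,5-dimethoxy-4-methylphenol, via pinacol boronate 16 (not isolated)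
Conditions: B2pin2 (0.6 equiv), [Ir(OMe)(cod)]2 (cat.), dtbpy, THF, 80 °C; then aq. H2O2, NaOH, 0 °C to rt
Reagents that add atoms: hydrogen peroxide OO (oxygen of the phenol); bis(pinacolato)diboron CC1(C)OB(OC1(C)C)B1OC(C)(C)C(C)(C)O1 (boron of intermediate 16 only)
Why: sterically controlled iridium-catalysed C–H borylation should take the only ring C–H without an ortho substituent (C4, para to the methyl group), and oxidation of the C–B bond then places the hydroxyl at that carbon.

**Step 12**
Reactants: 17 3,5-dimethoxy-4-methylphenol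
Product: 19 1-(6-hydroxy-2,4-dimethoxy-3-methylphenyl)ethanone, via ketiminium chloride 18 (not isolated)
Conditions: MeCN, ZnCl2, HCl (g), Et2O, 0 °C to rt; then H2O, reflux
Reagents that add atoms: acetonitrile CC#N; water O
Why: Houben–Hoesch acylation of this phloroglucinol-type phenol can only occur at the two symmetry-equivalent carbons ortho to the hydroxyl (the para carbon carries the methyl group), so one ketone with the hydroxyl next to an unsubstituted carbon is expected.

**Step 13**
Reactants: 14 4-(benzyloxy)-3-{5,7-bis(benzyloxy)-2-[4-(benzyloxy)phenyl]-4-oxo-4H-chromen-8-yl}benzaldehyde; 19 1-(6-hydroxy-2,4-dimethoxy-3-methylphenyl)ethanone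
Product: 20 (E)-3-(4-(benzyloxy)-3-{5,7-bis(benzyloxy)-2-[4-(benzyloxy)phenyl]-4-oxo-4H-chromen-8-yl}phenyl)-1-(6-hydroxy-2,4-dimethoxy-3-methylphenyl)prop-2-en-1-one
Conditions: KOH (50% aq.), EtOH/THF, rt
Reagents that add atoms: none
Why: Claisen–Schmidt condensation of a methyl ketone with a non-enolisable aldehyde gives the conjugated E enone by E1cB dehydration, and the electron-rich 5,7-dialkoxyflavone, poorly electrophilic at C2, should survive hydroxide at room temperature.

**Step 14**
Reactants: 20 (E)-3-(4-(benzyloxy)-3-{5,7-bis(benzyloxy)-2-[4-(benzyloxy)phenyl]-4-oxo-4H-chromen-8-yl}phenyl)-1-(6-hydroxy-2,4-dimethoxy-3-methylphenyl)prop-2-en-1-one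
Product: 21 5,7-bis(benzyloxy)-2-[4-(benzyloxy)phenyl]-8-[2-(benzyloxy)-5-(5,7-dimethoxy-6-methyl-4-oxo-4H-chromen-2-yl)phenyl]-4H-chromen-4-one
Conditions: I2 (cat.), DMSO, 120 °C
Reagents that add atoms: none
Why: oxidative cyclisation of a 2'-hydroxychalcone proceeds by oxa-Michael closure through the only free hydroxyl followed by iodine-mediated dehydrogenation with DMSO as terminal oxidant, which fixes the 6-methyl-5,7-dimethoxy pattern of unit 1.

**Step 15**
Reactants: 21 5,7-bis(benzyloxy)-2-[4-(benzyloxy)phenyl]-8-[2-(benzyloxy)-5-(5,7-dimethoxy-6-methyl-4-oxo-4H-chromen-2-yl)phenyl]-4H-chromen-4-one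
Product: 22 8-[2-hydroxy-5-(5-hydroxy-7-methoxy-6-methyl-4-oxo-4H-chromen-2-yl)phenyl]-5,7-dihydroxy-2-(4-hydroxyphenyl)-4H-chromen-4-one (CNP0113589.0)
Conditions: BCl3 (excess), C6HMe5, CH2Cl2, −78 °C to rt; then H2O
Reagents that add atoms: none
Why: Lewis-acid ether cleavage with BCl3 removes aryl benzyl ethers at low temperature (pentamethylbenzene traps the benzyl cation) and cleaves only the methyl ether peri to a C4 carbonyl through a boron chelate, so the non-chelated 7-methoxy group of unit 1 should remain.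

**Compound list**
1 | 5-fluororesorcinol | Oc1cc(O)cc(F)c1 | starting material
2 | 1-(2-fluoro-4,6-dihydroxyphenyl)ethan-1-iminium chloride | CC(=[NH2+])c1c(O)cc(O)cc1F.[Cl-] | intermediate (not isolated)
3 | 1-(2-fluoro-4,6-dihydroxyphenyl)ethanone | CC(=O)c1c(O)cc(O)cc1F | intermediate
4 | 1-[2,4-bis(benzyloxy)-6-fluorophenyl]ethanone | CC(=O)c1c(F)cc(OCc2ccccc2)cc1OCc1ccccc1 | intermediate
5 | 1-[4,6-bis(benzyloxy)-3-bromo-2-fluorophenyl]ethanone | CC(=O)c1c(F)c(Br)c(OCc2ccccc2)cc1OCc1ccccc1 | intermediate
6 | 3-bromo-4-hydroxybenzaldehyde | O=Cc1ccc(O)c(Br)c1 | starting material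
7 | 4-(benzyloxy)-3-bromobenzaldehyde | O=Cc1ccc(OCc2ccccc2)c(Br)c1 | intermediate
8 | 2-[4-(benzyloxy)-3-bromophenyl]-1,3-dioxolane | Brc1cc(C2OCCO2)ccc1OCc1ccccc1 | intermediate
9 | 2-[4-(benzyloxy)-3-(4,4,5,5-tetramethyl-1,3,2-dioxaborolan-2-yl)phenyl]-1,3-dioxolane | CC1(C)OB(OC1(C)C)c1cc(C2OCCO2)ccc1OCc1ccccc1 | intermediate
10 | 1-{4,6-bis(benzyloxy)-3-[2-(benzyloxy)-5-(1,3-dioxolan-2-yl)phenyl]-2-fluorophenyl}ethanone | CC(=O)c1c(F)c(-c2cc(C3OCCO3)ccc2OCc2ccccc2)c(OCc2ccccc2)cc1OCc1ccccc1 | intermediate
11 | methyl 4-(benzyloxy)benzoate | COC(=O)c1ccc(OCc2ccccc2)cc1 | starting material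
12 | 1-{4,6-bis(benzyloxy)-3-[2-(benzyloxy)-5-(1,3-dioxolan-2-yl)phenyl]-2-fluorophenyl}-3-[4-(benzyloxy)phenyl]propane-1,3-dione | O=C(CC(=O)c1ccc(OCc2ccccc2)cc1)c1c(F)c(-c2cc(C3OCCO3)ccc2OCc2ccccc2)c(OCc2ccccc2)cc1OCc1ccccc1 | intermediate
13 | 5,7-bis(benzyloxy)-2-[4-(benzyloxy)phenyl]-8-[2-(benzyloxy)-5-(1,3-dioxolan-2-yl)phenyl]-4H-chromen-4-one | O=c1cc(-c2ccc(OCc3ccccc3)cc2)oc2c(-c3cc(C4OCCO4)ccc3OCc3ccccc3)c(OCc3ccccc3)cc(OCc3ccccc3)c12 | intermediate
14 | 4-(benzyloxy)-3-{5,7-bis(benzyloxy)-2-[4-(benzyloxy)phenyl]-4-oxo-4H-chromen-8-yl}benzaldehyde | O=Cc1ccc(OCc2ccccc2)c(-c2c(OCc3ccccc3)cc(OCc3ccccc3)c3c(=O)cc(-c4ccc(OCc5ccccc5)cc4)oc23)c1 | intermediate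
15 | 2,6-dimethoxytoluene | COc1cccc(OC)c1C | starting material
16 | 2-(3,5-dimethoxy-4-methylphenyl)-4,4,5,5-tetramethyl-1,3,2-dioxaborolane | COc1cc(B2OC(C)(C)C(C)(C)O2)cc(OC)c1C | intermediate (not isolated)
17 | 3,5-dimethoxy-4-methylphenol | COc1cc(O)cc(OC)c1C | intermediate
18 | 1-(6-hydroxy-2,4-dimethoxy-3-methylphenyl)ethan-1-iminium chloride | CC(=[NH2+])c1c(O)cc(OC)c(C)c1OC.[Cl-] | intermediate (not isolated)
19 | 1-(6-hydroxy-2,4-dimethoxy-3-methylphenyl)ethanone | CC(=O)c1c(O)cc(OC)c(C)c1OC | intermediate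
20 | (E)-3-(4-(benzyloxy)-3-{5,7-bis(benzyloxy)-2-[4-(benzyloxy)phenyl]-4-oxo-4H-chromen-8-yl}phenyl)-1-(6-hydroxy-2,4-dimethoxy-3-methylphenyl)prop-2-en-1-one | COc1cc(O)c(C(=O)/C=C/c2ccc(OCc3ccccc3)c(-c3c(OCc4ccccc4)cc(OCc4ccccc4)c4c(=O)cc(-c5ccc(OCc6ccccc6)cc5)oc34)c2)c(OC)c1C | intermediate
21 | 5,7-bis(benzyloxy)-2-[4-(benzyloxy)phenyl]-8-[2-(benzyloxy)-5-(5,7-dimethoxy-6-methyl-4-oxo-4H-chromen-2-yl)phenyl]-4H-chromen-4-one | COc1cc2oc(-c3ccc(OCc4ccccc4)c(-c4c(OCc5ccccc5)cc(OCc5ccccc5)c5c(=O)cc(-c6ccc(OCc7ccccc7)cc6)oc45)c3)cc(=O)c2c(OC)c1C | intermediate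
22 | 8-[2-hydroxy-5-(5-hydroxy-7-methoxy-6-methyl-4-oxo-4H-chromen-2-yl)phenyl]-5,7-dihydroxy-2-(4-hydroxyphenyl)-4H-chromen-4-one (CNP0113589.0) | COc1cc2oc(-c3ccc(O)c(-c4c(O)cc(O)c5c(=O)cc(-c6ccc(O)cc6)oc45)c3)cc(=O)c2c(O)c1C | target

**Step count**
Total steps: 15. Longest linear sequence: 10 steps (steps 1–3, 7–10 and 13–15 from 5-fluororesorcinol; the branch from 3-bromo-4-hydroxybenzaldehyde through steps 4–6 is equally long).

**Steps most likely to fail**

Step 9. The enolate oxygen may fail to reach the fluorine-bearing carbon. That carbon is shielded by the neighbouring aryl ring, and the activating ketone is weakened both by enolate conjugation and by the two benzyloxy groups. Forcing the reaction may then cause retro-Claisen cleavage of the diketone. The fallback is the established cross-coupling route to 8-arylflavones, setting out from boronate 9. Commercial apigenin would be perbenzylated (BnBr, K2CO3, DMF, 80 °C) to 5,7-bis(benzyloxy)-2-[4-(benzyloxy)phenyl]-4H-chromen-4-one F1. Iodination (N-iodosuccinimide, TFA, MeCN) would give 5,7-bis(benzyloxy)-2-[4-(benzyloxy)phenyl]-8-iodo-4H-chromen-4-one F2. Fully O-alkylated 5,7-dioxygenated flavones are expected to halogenate at C8, and the site would be confirmed by HMBC before use. Suzuki–Miyaura coupling of this iodide with 9 (Pd(OAc)2, SPhos, K3PO4, toluene/H2O) would return to the route at 13.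

Step 7. Oxidative addition and transmetalation at a bromide flanked by fluorine and benzyloxy may be slow. Protodeboronation of the ortho-alkoxy boronate, hydroxide attack on the ketone-activated C–F bond and aldol self-condensation would then compete. The fallback is a base-free Negishi coupling setting out from bromide 8. Bromine–lithium exchange (n-BuLi, THF, −78 °C) would give [2-(benzyloxy)-5-(1,3-dioxolan-2-yl)phenyl]lithium F3. Transmetalation with ZnCl2 would give [2-(benzyloxy)-5-(1,3-dioxolan-2-yl)phenyl]zinc chloride F4. Coupling of this zinc reagent with bromide 5 (Pd(OAc)2, SPhos, THF, 50 °C) would return to the route at 10.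

Step 3. Bromination at the carbon between the two benzyloxy groups (para to fluorine) may compete. That would carry the aryl group to C6 of the flavone without any visible failure of later steps. The fallback uses a free phenol as the stronger para director and sets out from 3. Selective benzylation of the hydroxyl that is not hydrogen-bonded (BnBr, 1 equiv, K2CO3, acetone, rt) would give 1-[4-(benzyloxy)-2-fluoro-6-hydroxyphenyl]ethanone F5. Bromination (NBS, MeCN, 0 °C) para to the free phenol, as in 2-hydroxy-4-methoxyacetophenone, which reacts at C5, would give 1-[4-(benzyloxy)-3-bromo-2-fluoro-6-hydroxyphenyl]ethanone F6. Benzylation of the remaining phenol (BnBr, K2CO3, DMF, 60 °C) would return to the route at 5.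

**Further compounds**
F1 | step 9 | 5,7-bis(benzyloxy)-2-[4-(benzyloxy)phenyl]-4H-chromen-4-one | O=c1cc(-c2ccc(OCc3ccccc3)cc2)oc2cc(OCc3ccccc3)cc(OCc3ccccc3)c12
F2 | step 9 | 5,7-bis(benzyloxy)-2-[4-(benzyloxy)phenyl]-8-iodo-4H-chromen-4-one | O=c1cc(-c2ccc(OCc3ccccc3)cc2)oc2c(I)c(OCc3ccccc3)cc(OCc3ccccc3)c12
F3 | step 7 | [2-(benzyloxy)-5-(1,3-dioxolan-2-yl)phenyl]lithium | [Li]c1cc(C2OCCO2)ccc1OCc1ccccc1
F4 | step 7 | [2-(benzyloxy)-5-(1,3-dioxolan-2-yl)phenyl]zinc chloride | Cl[Zn]c1cc(C2OCCO2)ccc1OCc1ccccc1
F5 | step 3 | 1-[4-(benzyloxy)-2-fluoro-6-hydroxyphenyl]ethanone | CC(=O)c1c(O)cc(OCc2ccccc2)cc1F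
F6 | step 3 | 1-[4-(benzyloxy)-3-bromo-2-fluoro-6-hydroxyphenyl]ethanone | CC(=O)c1c(O)cc(OCc2ccccc2)c(Br)c1F
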